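**Retrosynthetic overview**

1. Last C–O bonds: C15–OH comes from allylic hydroxylation of the C5 isopropenyl group (C3=C4–C15); the lactone C12(=O)–O6 comes from oxidation of the 2-methylene-1,4-diol O6–C6–C7–C11(=C13)–C12.
2. Key cut C6–C7: the carbinol carbon C6 lies between C5 and C7, each bearing a 2-propenyl unit. The ring C5–C10 is therefore closed last, by a type-I carbonyl-ene reaction of the acyclic aldehyde 22, which makes the only carbocycle, C6, C7 and C11=C13.
3. C5–C10: the 1,5-diene C2=C1–C10–C5–C4=C3 with quaternary C10 (methyl, vinyl) comes from an enantioselective Ireland–Claisen rearrangement of an (E)-allylic 3-methylbut-3-enoate (17 → 19).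
4. C8–C9: catalytic asymmetric vinylogous Mukaiyama aldol of (Z)-enal 6 with dienolate 9. The Roche-ester side chain is put on O8 before the rearrangement and is the only protection O8 ever carries.
5. Ring order: cyclohexane (step 14), then γ-lactone (step 16).

Key step: step 14

Remark: atoms are numbered as in elemanolides (ring C5–C10; vinyl C1=C2 and methyl C14 on C10; C3=C4–C15 on C5; C11(=C13)–C12 on C7). The sense of induction of the catalyst in step 5 and of the boron controller in step 11 is assigned by analogy; the antipodal catalyst or controller would be taken if either sense proved reversed.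

**Route**

Step 1
Reactants: 1 prop-2-yn-1-ol
Product: 3 (Z)-3-iodo-2-methylprop-2-en-1-ol, via alkenylmagnesium alkoxide 2 (not isolated)
Conditions: MeMgBr (2.5 equiv), CuI (10 mol %), THF/Et2O, −10 °C to rt; then I2, −10 °C; aq. NH4Cl
Reagents that add atoms: methylmagnesium bromide, C[Mg]Br; iodine, II
Why: Copper-catalysed, alkoxide-directed anti-carbomagnesiation puts methyl on C2 and magnesium on C3 cis to CH2O, and iodinolysis with retention should give the (Z)-iodide that fixes the later C7=C11 geometry.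

Step 2
Reactants: 3 (Z)-3-iodo-2-methylprop-2-en-1-ol
Product: 4 (Z)-tert-butyl[(3-iodo-2-methylprop-2-en-1-yl)oxy]dimethylsilane
Conditions: TBSCl, imidazole, CH2Cl2, rt
Reagents that add atoms: tert-butyldimethylsilyl chloride, CC(C)(C)[Si](C)(C)Cl
Why: Standard silylation of a primary alcohol; the vinyl iodide is inert.

Step 3
Reactants: 4 (Z)-tert-butyl[(3-iodo-2-methylprop-2-en-1-yl)oxy]dimethylsilane
Product: 6 (2Z)-4-[(tert-butyldimethylsilyl)oxy]-3-methylbut-2-enal, via alkenyllithium 5 (not isolated)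
Conditions: t-BuLi (2.1 equiv), Et2O, −78 °C; then DMF, −78 °C to 0 °C; aq. NH4Cl
Reagents that add atoms: N,N-dimethylformamide, CN(C)C=O
Why: Iodine–lithium exchange and formylation (Bouveault type) proceed with retention of olefin geometry at low temperature, so the (Z)-enal should result.

Step 4
Reactants: 7 methyl 3-methylbut-2-enoate
Product: 9 tert-butyl[(1-methoxy-3-methylbuta-1,3-dien-1-yl)oxy]dimethylsilane, via lithium dienolate 8 (not isolated)
Conditions: LDA, THF, −78 °C; then TBSCl, DMPU, −78 °C to rt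
Reagents that add atoms: tert-butyldimethylsilyl chloride, CC(C)(C)[Si](C)(C)Cl
Why: Kinetic γ-deprotonation of the senecioate and O-silylation give the silyl dienolate (E/Z mixture at the ketene acetal, of no consequence).

Step 5
Reactants: 6 (2Z)-4-[(tert-butyldimethylsilyl)oxy]-3-methylbut-2-enal; 9 tert-butyl[(1-methoxy-3-methylbuta-1,3-dien-1-yl)oxy]dimethylsilane
Product: 10 methyl (2E,5S,6Z)-8-[(tert-butyldimethylsilyl)oxy]-5-hydroxy-3,7-dimethylocta-2,6-dienoate
Conditions: SiCl4 (1.1 equiv), (S,S)-binaphthyldiamine-derived bisphosphoramide (2 mol %), i-Pr2NEt (10 mol %), CH2Cl2, −78 °C; aq. NaHCO3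
Reagents that add atoms: none
Why: Lewis-base-activated SiCl4 vinylogous Mukaiyama aldol: the dienolate attacks through its γ-carbon (C9) to give the (E)-enoate, and the chiral phosphoramide-bound silicon cation selects the aldehyde face, which sets C8.

Step 6
Reactants: 10 methyl (2E,5S,6Z)-8-[(tert-butyldimethylsilyl)oxy]-5-hydroxy-3,7-dimethylocta-2,6-dienoate
Product: 11 (2E,5S,6Z)-8-[(tert-butyldimethylsilyl)oxy]-3,7-dimethylocta-2,6-diene-1,5-diol
Conditions: DIBAL-H (3.3 equiv), CH2Cl2, −78 °C; Rochelle salt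
Reagents that add atoms: none
Why: 1,2-Reduction of the enoate to the primary allylic alcohol; olefin geometries, the silyl ether and C8 are untouched.

Step 7
Reactants: 11 (2E,5S,6Z)-8-[(tert-butyldimethylsilyl)oxy]-3,7-dimethylocta-2,6-diene-1,5-diol; 12 3-methylbut-3-enoic acid
Product: 13 (2E,5S,6Z)-8-[(tert-butyldimethylsilyl)oxy]-5-hydroxy-3,7-dimethylocta-2,6-dien-1-yl 3-methylbut-3-enoate
Conditions: 12 (1.0 equiv), DIC, DMAP (5 mol %), CH2Cl2, −20 °C
Reagents that add atoms: none
Why: Carbodiimide (Steglich) esterification should take the unhindered primary allylic hydroxyl before the flanked secondary one; low temperature and little DMAP keep the β,γ-olefin of the acid out of conjugation.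

Step 8
Reactants: 14 methyl (2R)-3-hydroxy-2-methylpropanoate
Product: 15 methyl (2R)-3-[(tert-butyldimethylsilyl)oxy]-2-methylpropanoate
Conditions: TBSCl, imidazole, CH2Cl2, rt
Reagents that add atoms: tert-butyldimethylsilyl chloride, CC(C)(C)[Si](C)(C)Cl
Why: Silylation of the primary hydroxyl of the Roche ester; the stereocentre is not involved.

Step 9
Reactants: 15 methyl (2R)-3-[(tert-butyldimethylsilyl)oxy]-2-methylpropanoate
Product: 16 (2R)-3-[(tert-butyldimethylsilyl)oxy]-2-methylpropanoic acid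
Conditions: LiOH, THF/MeOH/H2O, 0 °C to rt; then pH 3
Reagents that add atoms: lithium hydroxide, [Li+].[OH-]
Why: Mild saponification by acyl–oxygen cleavage, which should leave the α-stereocentre and the silyl ether intact.

Step 10
Reactants: 13 (2E,5S,6Z)-8-[(tert-butyldimethylsilyl)oxy]-5-hydroxy-3,7-dimethylocta-2,6-dien-1-yl 3-methylbut-3-enoate; 16 (2R)-3-[(tert-butyldimethylsilyl)oxy]-2-methylpropanoic acid
Product: 17 (2E,5S,6Z)-8-[(tert-butyldimethylsilyl)oxy]-3,7-dimethyl-1-[(3-methylbut-3-enoyl)oxy]octa-2,6-dien-5-yl (2R)-3-[(tert-butyldimethylsilyl)oxy]-2-methylpropanoate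
Conditions: 16 (1.3 equiv), DIC, DMAP (20 mol %), CH2Cl2, 0 °C to rt
Reagents that add atoms: none
Why: Steglich esterification of the remaining secondary allylic alcohol installs the final C8 ester, which from here on protects O8.

Step 11
Reactants: 17 (2E,5S,6Z)-8-[(tert-butyldimethylsilyl)oxy]-3,7-dimethyl-1-[(3-methylbut-3-enoyl)oxy]octa-2,6-dien-5-yl (2R)-3-[(tert-butyldimethylsilyl)oxy]-2-methylpropanoate
Product: 19 (2S,3S,5S,6Z)-8-[(tert-butyldimethylsilyl)oxy]-5-{[(2R)-3-[(tert-butyldimethylsilyl)oxy]-2-methylpropanoyl]oxy}-3-ethenyl-3,7-dimethyl-2-(prop-1-en-2-yl)oct-6-enoic acid, via boron ketene acetal 18 (not isolated)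
Conditions: preformed (4R,5R)-2-bromo-4,5-diphenyl-1,3-bis{[3,5-bis(trifluoromethyl)phenyl]sulfonyl}-1,3,2-diazaborolidine (1.5 equiv), Et3N, toluene/hexane, −78 °C, then 4 °C to rt; aqueous work-up
Reagents that add atoms: none
Why: Enantioselective Ireland–Claisen rearrangement, closely precedented for geranyl-type esters of this acid: soft enolisation takes the doubly activated CH2 of the butenoate and not the α-branched C8 ester; the chair with the (E)-C1=C10 olefin and the (E)-O-boron enolate places isopropenyl trans to the new vinyl group; the chiral diazaborolidine fixes the absolute sense at C5 and quaternary C10.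

Step 12
Reactants: 19 (2S,3S,5S,6Z)-8-[(tert-butyldimethylsilyl)oxy]-5-{[(2R)-3-[(tert-butyldimethylsilyl)oxy]-2-methylpropanoyl]oxy}-3-ethenyl-3,7-dimethyl-2-(prop-1-en-2-yl)oct-6-enoic acid
Product: 21 (2S,3S,5S,6Z)-8-[(tert-butyldimethylsilyl)oxy]-3-ethenyl-1-hydroxy-3,7-dimethyl-2-(prop-1-en-2-yl)oct-6-en-5-yl (2R)-3-[(tert-butyldimethylsilyl)oxy]-2-methylpropanoate, via mixed anhydride 20 (not isolated)
Conditions: i-BuOCOCl, N-methylmorpholine, THF, −15 °C; then NaBH4, H2O, 0 °C
Reagents that add atoms: none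
Why: Reduction of the acid through its mixed carbonic anhydride with borohydride spares the ester, the silyl ethers and all olefins; C5 is not enolised.

Step 13
Reactants: 21 (2S,3S,5S,6Z)-8-[(tert-butyldimethylsilyl)oxy]-3-ethenyl-1-hydroxy-3,7-dimethyl-2-(prop-1-en-2-yl)oct-6-en-5-yl (2R)-3-[(tert-butyldimethylsilyl)oxy]-2-methylpropanoate
Product: 22 (2S,3S,5S,6Z)-8-[(tert-butyldimethylsilyl)oxy]-3-ethenyl-3,7-dimethyl-1-oxo-2-(prop-1-en-2-yl)oct-6-en-5-yl (2R)-3-[(tert-butyldimethylsilyl)oxy]-2-methylpropanoate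
Conditions: Dess–Martin periodinane, NaHCO3, CH2Cl2, 0 °C; used directly
Reagents that add atoms: none
Why: Buffered Dess–Martin oxidation should give the α-branched β,γ-unsaturated aldehyde without epimerisation at C5 or migration of the olefin.

Step 14
Reactants: 22 (2S,3S,5S,6Z)-8-[(tert-butyldimethylsilyl)oxy]-3-ethenyl-3,7-dimethyl-1-oxo-2-(prop-1-en-2-yl)oct-6-en-5-yl (2R)-3-[(tert-butyldimethylsilyl)oxy]-2-methylpropanoate
Product: 23 (5S,6R,7S,8S,10S)-12-[(tert-butyldimethylsilyl)oxy]-6-hydroxyelema-1,3,11(13)-trien-8-yl (2R)-3-[(tert-butyldimethylsilyl)oxy]-2-methylpropanoate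
Conditions: Me2AlCl (1.5 equiv), CH2Cl2, −78 °C to −40 °C
Reagents that add atoms: none
Why: Me2AlCl activates the aldehyde and the trisubstituted olefin adds through C7 to C6 while a hydrogen of the C13 methyl group passes to oxygen (type-I intramolecular carbonyl-ene reaction, concerted but asynchronous with positive charge at tertiary C11); the closest known reaction is the citronellal-to-isopulegol cyclisation. The cyclohexane closes at C6–C7 through a chair in which the C5 isopropenyl and the C8 acyloxy group are equatorial and the C10 methyl group is axial. C6 (hydroxyl equatorial, α) and C7 (alkenyl equatorial, β) are set by this chair, trans to each other and to their neighbours C5 and C8; the flipped chair would put the C8 oxygen syn-axial to the C10 vinyl group and the isopropenyl group axial. The (Z) geometry of C7=C11 places CH3 trans to C8, the only position from which the carbonyl oxygen can take a hydrogen, so C11=C13 forms and C12 keeps its oxygen. The aldehyde is the only carbonyl that can reach a nucleophilic olefin in an unstrained ring; the vinyl and 1,1-disubstituted olefins cannot.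

Step 15
Reactants: 23 (5S,6R,7S,8S,10S)-12-[(tert-butyldimethylsilyl)oxy]-6-hydroxyelema-1,3,11(13)-trien-8-yl (2R)-3-[(tert-butyldimethylsilyl)oxy]-2-methylpropanoate
Product: 24 (5S,6R,7S,8S,10S)-6,12-dihydroxyelema-1,3,11(13)-trien-8-yl (2R)-3-hydroxy-2-methylpropanoate
Conditions: HF·pyridine, pyridine, THF, 0 °C to rt
Reagents that add atoms: none
Why: Buffered acidic desilylation removes both primary silyl ethers and avoids the base-induced acyl shift from O8 to O6.

Step 16
Reactants: 24 (5S,6R,7S,8S,10S)-6,12-dihydroxyelema-1,3,11(13)-trien-8-yl (2R)-3-hydroxy-2-methylpropanoate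
Product: 27 (5S,6R,7R,8S,10S)-8-{[(2R)-3-hydroxy-2-methylpropanoyl]oxy}elema-1,3,11(13)-trien-12,6-olide, via enal 25 (not isolated), via lactol 26 (not isolated)
Conditions: activated MnO2 (excess), CH2Cl2, rt
Reagents that add atoms: none
Why: MnO2 oxidises only the allylic C12 alcohol; the enal is trapped by O6 as the five-membered lactol, which is oxidised on to the trans-fused α-methylene-γ-lactone (tandem oxidative lactonisation). The saturated side-chain alcohol is not touched.

Step 17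
Reactants: 27 (5S,6R,7R,8S,10S)-8-{[(2R)-3-hydroxy-2-methylpropanoyl]oxy}elema-1,3,11(13)-trien-12,6-olide
Product: 28 (5R,6R,7R,8S,10S)-15-hydroxy-8-{[(2R)-3-hydroxy-2-methylpropanoyl]oxy}elema-1,3,11(13)-trien-12,6-olide (target)
Conditions: SeO2 (0.3 equiv), t-BuOOH (3 equiv), CH2Cl2, 0 °C to rt
Reagents that add atoms: selenium dioxide, O=[Se]=O; tert-butyl hydroperoxide, CC(C)(C)OO
Why: Catalytic SeO2 allylic hydroxylation (ene reaction, then [2,3]-shift) should act only on the C3=C4 isopropenyl group, at its methyl group: the vinyl group has no allylic hydrogen and the lactone methylene is electron-poor.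

**Compound list**

1 | prop-2-yn-1-ol | C#CCO | starting material
2 | cyclic alkenylmagnesium alkoxide (4-methyl-2,5-dihydro-1,2-oxamagnesole) | CC1=C[Mg]OC1 | intermediate (not isolated)
3 | (Z)-3-iodo-2-methylprop-2-en-1-ol | C/C(CO)=C/I | intermediate
4 | (Z)-tert-butyl[(3-iodo-2-methylprop-2-en-1-yl)oxy]dimethylsilane | C/C(CO[Si](C)(C)C(C)(C)C)=C/I | intermediate
5 | (Z)-3-[(tert-butyldimethylsilyl)oxy]-2-methylprop-1-enyllithium | C/C(CO[Si](C)(C)C(C)(C)C)=C/[Li] | intermediate (not isolated)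
6 | (2Z)-4-[(tert-butyldimethylsilyl)oxy]-3-methylbut-2-enal | C/C(CO[Si](C)(C)C(C)(C)C)=C/C=O | intermediate
7 | methyl 3-methylbut-2-enoate | COC(=O)C=C(C)C | starting material
8 | lithium 1-methoxy-3-methylbuta-1,3-dien-1-olate | [Li]OC(OC)=CC(C)=C | intermediate (not isolated)
9 | tert-butyl[(1-methoxy-3-methylbuta-1,3-dien-1-yl)oxy]dimethylsilane (E/Z mixture) | COC(O[Si](C)(C)C(C)(C)C)=CC(C)=C | intermediate
10 | methyl (2E,5S,6Z)-8-[(tert-butyldimethylsilyl)oxy]-5-hydroxy-3,7-dimethylocta-2,6-dienoate | COC(=O)/C=C(\C)C[C@H](O)/C=C(/C)CO[Si](C)(C)C(C)(C)C | intermediate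
11 | (2E,5S,6Z)-8-[(tert-butyldimethylsilyl)oxy]-3,7-dimethylocta-2,6-diene-1,5-diol | OC/C=C(\C)C[C@H](O)/C=C(/C)CO[Si](C)(C)C(C)(C)C | intermediate
12 | 3-methylbut-3-enoic acid | C=C(C)CC(=O)O | starting material
13 | (2E,5S,6Z)-8-[(tert-butyldimethylsilyl)oxy]-5-hydroxy-3,7-dimethylocta-2,6-dien-1-yl 3-methylbut-3-enoate | C=C(C)CC(=O)OC/C=C(\C)C[C@H](O)/C=C(/C)CO[Si](C)(C)C(C)(C)C | intermediate
14 | methyl (2R)-3-hydroxy-2-methylpropanoate | COC(=O)[C@H](C)CO | starting material
15 | methyl (2R)-3-[(tert-butyldimethylsilyl)oxy]-2-methylpropanoate | COC(=O)[C@H](C)CO[Si](C)(C)C(C)(C)C | intermediate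
16 | (2R)-3-[(tert-butyldimethylsilyl)oxy]-2-methylpropanoic acid | OC(=O)[C@H](C)CO[Si](C)(C)C(C)(C)C | intermediate
17 | (2E,5S,6Z)-8-[(tert-butyldimethylsilyl)oxy]-3,7-dimethyl-1-[(3-methylbut-3-enoyl)oxy]octa-2,6-dien-5-yl (2R)-3-[(tert-butyldimethylsilyl)oxy]-2-methylpropanoate | C=C(C)CC(=O)OC/C=C(\C)C[C@H](OC(=O)[C@H](C)CO[Si](C)(C)C(C)(C)C)/C=C(/C)CO[Si](C)(C)C(C)(C)C | intermediate
18 | (E)-O-boron ketene acetal of 17 carrying the (4R,5R)-diazaborolidinyl group on oxygen | C=C(C)/C=C(/OB1N(S(=O)(=O)c2cc(cc(c2)C(F)(F)F)C(F)(F)F)[C@H](c2ccccc2)[C@@H](c2ccccc2)N1S(=O)(=O)c1cc(cc(c1)C(F)(F)F)C(F)(F)F)OC/C=C(\C)C[C@H](OC(=O)[C@H](C)CO[Si](C)(C)C(C)(C)C)/C=C(/C)CO[Si](C)(C)C(C)(C)C | intermediate (not isolated)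
19 | (2S,3S,5S,6Z)-8-[(tert-butyldimethylsilyl)oxy]-5-{[(2R)-3-[(tert-butyldimethylsilyl)oxy]-2-methylpropanoyl]oxy}-3-ethenyl-3,7-dimethyl-2-(prop-1-en-2-yl)oct-6-enoic acid | C=C[C@](C)(C[C@H](OC(=O)[C@H](C)CO[Si](C)(C)C(C)(C)C)/C=C(/C)CO[Si](C)(C)C(C)(C)C)[C@@H](C(=O)O)C(C)=C | intermediate
20 | isobutyl carbonic mixed anhydride of 19 | C=C[C@](C)(C[C@H](OC(=O)[C@H](C)CO[Si](C)(C)C(C)(C)C)/C=C(/C)CO[Si](C)(C)C(C)(C)C)[C@@H](C(=O)OC(=O)OCC(C)C)C(C)=C | intermediate (not isolated)
21 | (2S,3S,5S,6Z)-8-[(tert-butyldimethylsilyl)oxy]-3-ethenyl-1-hydroxy-3,7-dimethyl-2-(prop-1-en-2-yl)oct-6-en-5-yl (2R)-3-[(tert-butyldimethylsilyl)oxy]-2-methylpropanoate | C=C[C@](C)(C[C@H](OC(=O)[C@H](C)CO[Si](C)(C)C(C)(C)C)/C=C(/C)CO[Si](C)(C)C(C)(C)C)[C@@H](CO)C(C)=C | intermediate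
22 | (2S,3S,5S,6Z)-8-[(tert-butyldimethylsilyl)oxy]-3-ethenyl-3,7-dimethyl-1-oxo-2-(prop-1-en-2-yl)oct-6-en-5-yl (2R)-3-[(tert-butyldimethylsilyl)oxy]-2-methylpropanoate | C=C[C@](C)(C[C@H](OC(=O)[C@H](C)CO[Si](C)(C)C(C)(C)C)/C=C(/C)CO[Si](C)(C)C(C)(C)C)[C@@H](C=O)C(C)=C | intermediate
23 | (5S,6R,7S,8S,10S)-12-[(tert-butyldimethylsilyl)oxy]-6-hydroxyelema-1,3,11(13)-trien-8-yl (2R)-3-[(tert-butyldimethylsilyl)oxy]-2-methylpropanoate | C=C[C@]1(C)C[C@H](OC(=O)[C@H](C)CO[Si](C)(C)C(C)(C)C)[C@@H](C(=C)CO[Si](C)(C)C(C)(C)C)[C@H](O)[C@H]1C(C)=C | intermediate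
24 | (5S,6R,7S,8S,10S)-6,12-dihydroxyelema-1,3,11(13)-trien-8-yl (2R)-3-hydroxy-2-methylpropanoate | C=C[C@]1(C)C[C@H](OC(=O)[C@H](C)CO)[C@@H](C(=C)CO)[C@H](O)[C@H]1C(C)=C | intermediate
25 | (5S,6R,7S,8S,10S)-6-hydroxy-12-oxoelema-1,3,11(13)-trien-8-yl (2R)-3-hydroxy-2-methylpropanoate | C=C[C@]1(C)C[C@H](OC(=O)[C@H](C)CO)[C@@H](C(=C)C=O)[C@H](O)[C@H]1C(C)=C | intermediate (not isolated)
26 | (5S,6R,7R,8S,10S)-12-hydroxy-6,12-epoxyelema-1,3,11(13)-trien-8-yl (2R)-3-hydroxy-2-methylpropanoate (lactol, both C12 epimers) | C=C[C@]1(C)C[C@H](OC(=O)[C@H](C)CO)[C@H]2C(=C)C(O)O[C@@H]2[C@H]1C(C)=C | intermediate (not isolated)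
27 | (5S,6R,7R,8S,10S)-8-{[(2R)-3-hydroxy-2-methylpropanoyl]oxy}elema-1,3,11(13)-trien-12,6-olide | C=C[C@]1(C)C[C@H](OC(=O)[C@H](C)CO)[C@H]2C(=C)C(=O)O[C@@H]2[C@H]1C(C)=C | intermediate
28 | (5R,6R,7R,8S,10S)-15-hydroxy-8-{[(2R)-3-hydroxy-2-methylpropanoyl]oxy}elema-1,3,11(13)-trien-12,6-olide (CNP0133858.1) | C=C[C@]1(C)C[C@H](OC(=O)[C@H](C)CO)[C@H]2C(=C)C(=O)O[C@@H]2[C@H]1C(=C)CO | target

**Totals**

Total step count: 17. Longest linear sequence: 14 steps (1–3, 5–7, 10–17).

**Steps most likely to fail**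

Step 14 (carbonyl-ene closure). What may go wrong:
- loss of chair selectivity through allylic 1,3-strain between the equatorial C8 acyloxy group and the cis CH2OSi group on C11;
- ionisation of the allylic C8 ester, or capture of the C11 cation by its carbonyl oxygen, under the aluminium Lewis acid;
- epimerisation of C5 in aldehyde 22.

Fallback, from 19 back to 23: the ring is closed at the ketone level and C6 is set separately. Acid 19 is converted with 1-chloro-N,N,2-trimethylprop-1-en-1-amine (CH2Cl2, 0 °C) into the acid chloride F1. EtAlCl2 (CH2Cl2, −78 °C) should bring about ene-type intramolecular acylation of the C7=C11 olefin to the β,γ-unsaturated cyclohexanone F2, whose C7 substituent is equatorial or can become so by enolisation. Reduction with SmI2/i-PrOH in THF should give the thermodynamically favoured equatorial 6α-alcohol 23. Hydride reagents are avoided because the axial C10 methyl group would steer them to the axial alcohol.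

Step 5 (vinylogous aldol). What may go wrong:
- Z-to-E isomerisation of the γ-silyloxy enal at the silicon Lewis acid;
- insufficient facial selectivity on a β,β-disubstituted enal.

Fallback, from 6 and 9 back to 10: C8 is set by reagent-controlled reduction. A BF3·OEt2-mediated Mukaiyama aldol (CH2Cl2, −78 °C) should give 10 together with its enantiomer ent-10 F3. Dess–Martin oxidation of the mixture gives the dienone F4. Reduction with (R)-2-methyl-CBS-oxazaborolidine and catecholborane (toluene, −78 °C), with the Z-alkenyl group as the large substituent, should return (5S)-10.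

Step 17 (allylic hydroxylation). What may go wrong:
- over-oxidation to the C15 enal;
- competing attack at the tertiary C5–H;
- low conversion on the hindered olefin.

Fallback, from 27 back to 28: oxygen is brought in by substitution. Ene-type chlorination of the isopropenyl group (Ca(OCl)2, solid CO2, CH2Cl2/H2O, 0 °C) should give the allylic chloride F5; the acrylate-type and vinyl olefins do not react in this way. Silver-assisted hydrolysis (AgBF4, acetone/H2O, rt) through the symmetrical 2-substituted allyl cation should then give 28.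

**Further compounds**

F1 | step 14 | (2S,3S,5S,6Z)-8-[(tert-butyldimethylsilyl)oxy]-5-{[(2R)-3-[(tert-butyldimethylsilyl)oxy]-2-methylpropanoyl]oxy}-3-ethenyl-3,7-dimethyl-2-(prop-1-en-2-yl)oct-6-enoyl chloride | C=C[C@](C)(C[C@H](OC(=O)[C@H](C)CO[Si](C)(C)C(C)(C)C)/C=C(/C)CO[Si](C)(C)C(C)(C)C)[C@@H](C(Cl)=O)C(C)=C
F2 | step 14 | (5S,7R,8S,10S)-12-[(tert-butyldimethylsilyl)oxy]-6-oxoelema-1,3,11(13)-trien-8-yl (2R)-3-[(tert-butyldimethylsilyl)oxy]-2-methylpropanoate | C=C[C@]1(C)C[C@H](OC(=O)[C@H](C)CO[Si](C)(C)C(C)(C)C)[C@@H](C(=C)CO[Si](C)(C)C(C)(C)C)C(=O)[C@H]1C(C)=C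
F3 | step 5 | methyl (2E,5R,6Z)-8-[(tert-butyldimethylsilyl)oxy]-5-hydroxy-3,7-dimethylocta-2,6-dienoate (ent-10) | COC(=O)/C=C(\C)C[C@@H](O)/C=C(/C)CO[Si](C)(C)C(C)(C)C
F4 | step 5 | methyl (2E,6Z)-8-[(tert-butyldimethylsilyl)oxy]-3,7-dimethyl-5-oxoocta-2,6-dienoate | COC(=O)/C=C(\C)CC(=O)/C=C(/C)CO[Si](C)(C)C(C)(C)C
F5 | step 17 | (5R,6R,7R,8S,10S)-15-chloro-8-{[(2R)-3-hydroxy-2-methylpropanoyl]oxy}elema-1,3,11(13)-trien-12,6-olide | C=C[C@]1(C)C[C@H](OC(=O)[C@H](C)CO)[C@H]2C(=C)C(=O)O[C@@H]2[C@H]1C(=C)CCl
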